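**Retrosynthetic overview**

1. The butenolide is made last: the C15–C16 bond comes from a catalyst-controlled vinylogous Mukaiyama aldol of a 2-silyloxyfuran with the C15 enal, and the C13=C14 alkene from a terminal alkyne by carboalumination.
2. Ring B is closed in one Lewis-acid formal (4+2) annulation: a 3-alkoxycyclobutanone (latent C6 oxocarbenium / C9 enolate 1,4-dipole, made by ketene–vinyl ether (2+2) cycloaddition) bonds C6 to C5 and C9 to C10 of the ring-A alkene.
3. Enabling feature: in ring B the C6 oxygen and the C8 exocyclic carbon are 1,3-related (a β-oxy-ketone retron), and C18 on C4 of ring A lies on the α face, the face on which C9 must bond to C10. The C18 oxygen can therefore carry the four-carbon unit; the temporary tetrahydrofuran C4–C18–O–C6–C5 is opened again by β-elimination, C5 and C9 then settle to the trans-decalin, and the 6α-oxygen is put back by α-face epoxidation and reduction.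
4. Ring order: ring A (C4 set by asymmetric conjugate addition to 3-methylcyclohexenone), then temporary tetrahydrofuran plus ring B (key step), then the butenolide.

Key step: step 6

Remark: labdane numbering is used (C1–C10 decalin, C17 = CH2 on C8, C18 = oxygenated carbon on C4 (α), C19/C20 = methyls on C4/C10, C11–C16 side chain, C15 the carbinol, C16 the lactone CH). The target is treated as the open hydroxy aldehyde, because a lactol between C18 and the 6α-oxygen would need a trans,trans-fused five-membered ring.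

**Route**

Step 1
Reactants: 1 3-methylcyclohex-2-en-1-one; 2 (chloromethyl)(isopropoxy)dimethylsilane
Product: 5 (R)-3-methyl-3-{[isopropoxy(dimethyl)silyl]methyl}cyclohex-1-en-1-yl trifluoromethanesulfonate, via Grignard reagent 3 (not isolated), via magnesium enolate 4 (not isolated)
Conditions: 2, Mg, THF; then 1, Cu(OTf)2 (3 mol%), chiral imidazolinium salt (NHC ligand precursor, 4 mol%), Et2O, 0 °C; then PhNTf2, 0 → 23 °C
Reagents that add atoms: N-phenylbis(trifluoromethanesulfonimide), O=S(=O)(N(c1ccccc1)S(=O)(=O)C(F)(F)F)C(F)(F)F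
Why: Copper-catalysed asymmetric conjugate addition of the silylmethyl Grignard reagent to the β-methyl enone should set the C4 quaternary centre (ligand antipode chosen for R), and O-triflation of the regio-defined magnesium enolate in the same flask fixes the future C5=C10 alkene position.

Step 2
Reactants: 5 enol triflate
Product: 6 (R)-[(1,3-dimethylcyclohex-2-en-1-yl)methyl](isopropoxy)dimethylsilane
Conditions: Me2CuLi, THF, −20 °C
Reagents that add atoms: lithium dimethylcuprate, [Li+].C[Cu-]C
Why: Cross-coupling of the alkenyl triflate with the cuprate should replace OTf by the C10 methyl group without touching the C4 centre.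

Step 3
Reactants: 6 alkoxysilane
Product: 7 (R)-(1,3-dimethylcyclohex-2-en-1-yl)methanol
Conditions: H2O2 (30%), KF, KHCO3, THF/MeOH, 23 °C
Reagents that add atoms: hydrogen peroxide, OO
Why: Tamao oxidation should convert the C–Si bond into the C18–OH bond and leave the trisubstituted alkene intact.

Step 4
Reactants: 7 ring-A alcohol
Product: 8 (R)-1-[(ethenyloxy)methyl]-1,3-dimethylcyclohex-2-ene
Conditions: [Ir(cod)Cl]2 (1 mol%), Na2CO3 (0.6 equiv), vinyl acetate, toluene, 100 °C
Reagents that add atoms: vinyl acetate, C=COC(C)=O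
Why: Iridium-catalysed transfer vinylation of the primary alcohol should give the vinyl ether needed for the ketene cycloaddition.

Step 5
Reactants: 8 vinyl ether; 9 hex-5-ynoic acid
Product: 12 2-(but-3-yn-1-yl)-3-{[(1R)-1,3-dimethylcyclohex-2-en-1-yl]methoxy}cyclobutan-1-one (stereoisomer mixture at the two cyclobutanone carbons), via acid chloride 10 (not isolated), via alkylketene 11 (not isolated)
Conditions: 9, (COCl)2, cat. DMF, CH2Cl2; evaporate; slow addition to 8, Et3N, MeCN, 80 °C
Reagents that add atoms: none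
Why: Dehydrochlorination should give an alkylketene that undergoes regioselective ketene–enol ether (2+2) cycloaddition (carbonyl carbon to the CH2 terminus) with the vinyl ether and not with the ring alkene; both new stereocentres are erased in step 6.

Step 6
Reactants: 12 cyclobutanone
Product: 15 tricyclic keto ether 9-(but-3-yn-1-yl)-6α,18-epoxy-4β,10β-dimethyl-5βH-decalin-8-one (rings A/B cis-fused; C9 epimers), via zwitterion 13 (not isolated), via C10 carbocation 14 (not isolated)
Conditions: SnCl4 (0.3 equiv), CH2Cl2, −78 → −40 °C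
Reagents that add atoms: none
Why: Proposed new method: SnCl4 binds the cyclobutanone carbonyl and heterolyses the strained C6–C9 bond of 12 (push from the alkoxy oxygen, pull from the carbonyl) to zwitterion 13; its C6 oxocarbenium ion is attacked by C5 of the ring-A alkene (5-exo Prins closure of the tetrahydrofuran C4–C18–O–C6–C5, Markovnikov, giving tertiary cation 14 at C10), and the tin enolate then bonds C9 to C10 (six-membered ring B, enolendo closure), so C5–C6 and C9–C10 form in one operation. The closest known reaction type is the Lewis-acid formal (4+2) cycloaddition of 3-alkoxycyclobutanones with allylsilanes, silyl enol ethers and tethered alkenes; new here is that the alkene is tethered through the alkoxy oxygen. The quaternary centre C10 is controlled by the C4 stereocentre: the C18–O tether can reach only the α face of C5, and the enolate should collapse onto the same face of the neighbouring cation, whose β face is screened by the C4 methyl group. C5 and C6 form cis on the new tetrahydrofuran and C9 as a mixture, but all three are reset in step 7 (C6 becomes sp2, C5 and C9 equilibrate). The step therefore needs only α-face bonding at C10 and attack of the oxocarbenium ion at C5 rather than C10; the latter is secured by tertiary-cation formation and the five-membered ring size. Collapse of 13 to an open β-alkoxy enone is the main competing path and should be held back by the intramolecular trap and the low temperature.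

Step 7
Reactants: 15 tricyclic keto ether
Product: 17 trans-fused enone 9β-(but-3-yn-1-yl)-4β,10β-dimethyl-4α-[(triethylsilyloxy)methyl]-5αH-dec-6-en-8-one ring system (9αH), via bis-silyl dienol ether 16 (not isolated)
Conditions: TESOTf, Et3N, CH2Cl2, −78 → 23 °C; then K2CO3, MeOH, 23 °C
Reagents that add atoms: triethylsilyl trifluoromethanesulfonate, CC[Si](CC)(CC)OS(=O)(=O)C(F)(F)F
Why: Soft enolisation towards C7 and silyl-triflate-assisted β-elimination (retro-oxa-Michael) of the C6–O bond should open the tetrahydrofuran with silylation of the C18 oxygen, and methanolysis of the dienol silyl ether then lets the dienolate be protonated at C5 from the α face (β face blocked by the C4 and C10 methyl groups) and C9 become equatorial, giving the thermodynamically preferred trans-decalin.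

Step 8
Reactants: 17 enone
Product: 18 6α,7α-epoxy-8-ketone
Conditions: t-BuOOH, DBU, CH2Cl2, 0 → 23 °C
Reagents that add atoms: tert-butyl hydroperoxide, CC(C)(C)OO
Why: Nucleophilic (Weitz–Scheffer) epoxidation of the enone should occur from the α face, because the β face at C6 is flanked by the axial C19 and C20 methyl groups; this sets the C6 oxygen α.

Step 9
Reactants: 18 epoxy ketone
Product: 19 6α-hydroxy-8-ketone
Conditions: SmI2, THF/MeOH, −90 °C
Reagents that add atoms: none
Why: Single-electron reduction of the α,β-epoxy ketone cleaves only the C7–O bond next to the carbonyl, so the 6α-hydroxyl of the β-hydroxy ketone keeps its configuration.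

Step 10
Reactants: 19 hydroxy ketone
Product: 20 6α,18-bis(triethylsilyloxy)-8-ketone
Conditions: TESOTf, 2,6-lutidine, CH2Cl2, −78 °C
Reagents that add atoms: triethylsilyl trifluoromethanesulfonate, CC[Si](CC)(CC)OS(=O)(=O)C(F)(F)F
Why: Silyl-triflate silylation of the hindered secondary alcohol at low temperature protects C6–OH without β-elimination.

Step 11
Reactants: 20 ketone
Product: 21 8(17)-methylene compound with terminal alkyne side chain
Conditions: Zn, CH2Br2, TiCl4, THF/CH2Cl2, 0 → 23 °C
Reagents that add atoms: dibromomethane, BrCBr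
Why: Takai–Lombardo methylenation converts the hindered, enolisable C8 ketone into the exocyclic methylene under non-basic conditions, so C9 and the β-silyloxy group should not be disturbed.

Step 12
Reactants: 21 terminal alkyne
Product: 23 (E)-allylic alcohol (C15–OH), via alkenylalane 22 (not isolated)
Conditions: Me3Al, Cp2ZrCl2 (0.25 equiv), CH2Cl2, 0 → 23 °C; then (CH2O)n
Reagents that add atoms: trimethylaluminium, C[Al](C)C; formaldehyde (from paraformaldehyde), C=O
Why: Zirconium-catalysed syn-carboalumination (Negishi) of the terminal alkyne and trapping of the alkenylalane with formaldehyde should give the trisubstituted allylic alcohol; syn addition fixes the E geometry of C13=C14.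

Step 13
Reactants: 23 allylic alcohol
Product: 24 (E)-enal (C15 aldehyde)
Conditions: MnO2, CH2Cl2, 23 °C
Reagents that add atoms: none
Why: Allylic oxidation with MnO2 gives the enal without loss of alkene geometry.

Step 14
Reactants: 25 4-methylfuran-2(5H)-one
Product: 26 4-methyl-2-(trimethylsilyloxy)furan
Conditions: TMSOTf, Et3N, CH2Cl2, 0 °C
Reagents that add atoms: trimethylsilyl trifluoromethanesulfonate, C[Si](C)(C)OS(=O)(=O)C(F)(F)F
Why: Soft enolisation and O-silylation of the butenolide gives the silyloxyfuran nucleophile.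

Step 15
Reactants: 24 enal; 26 silyloxyfuran
Product: 27 (15S,16S)-hydroxy butenolide (6α,18-bis-silyl ether)
Conditions: Ti(OiPr)4/(R)-BINOL (20 mol%), Et2O, −20 °C; then 1 M HCl, THF
Reagents that add atoms: none
Why: Catalytic asymmetric vinylogous Mukaiyama aldol reaction at the furan γ-carbon: the chiral titanium–BINOL Lewis acid should control the aldehyde face (C15, S) and the open transition state the syn (threo) relation to C16 (S), the BINOL antipode being the one that delivers this pair.

Step 16
Reactants: 27 hydroxy butenolide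
Product: 28 6α,15,18-tris(triethylsilyl) ether
Conditions: TESOTf, 2,6-lutidine, CH2Cl2, −78 °C
Reagents that add atoms: triethylsilyl trifluoromethanesulfonate, CC[Si](CC)(CC)OS(=O)(=O)C(F)(F)F
Why: Silylation protects the allylic C15 hydroxyl against the oxidation in step 17.

Step 17
Reactants: 28 tris-silyl ether
Product: 29 18-aldehyde 6α,15-bis(triethylsilyl) ether
Conditions: (COCl)2, DMSO, CH2Cl2, −78 → −30 °C; then Et3N
Reagents that add atoms: none
Why: Under Swern conditions a primary triethylsilyl ether is oxidised directly to the aldehyde while secondary triethylsilyl ethers survive, so only C18 should be converted.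

Step 18
Reactants: 29 aldehyde
Product: 30 target CNP0113661.1
Conditions: HF·pyridine, THF/pyridine, 0 °C
Reagents that add atoms: none
Why: Fluoride-mediated desilylation frees the C6 and C15 hydroxyl groups under conditions that should spare the aldehyde, the butenolide and the alkenes.

**Compound list**

1 | 3-methylcyclohex-2-en-1-one | CC1=CC(=O)CCC1 | starting material
2 | (chloromethyl)(isopropoxy)dimethylsilane | CC(C)O[Si](C)(C)CCl | starting material
3 | {[isopropoxy(dimethyl)silyl]methyl}magnesium chloride | CC(C)O[Si](C)(C)C[Mg]Cl | intermediate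
4 | chloromagnesium (R)-3-methyl-3-{[isopropoxy(dimethyl)silyl]methyl}cyclohex-1-en-1-olate | Cl[Mg]OC1=C[C@](C)(C[Si](C)(C)OC(C)C)CCC1 | intermediate
5 | (R)-3-methyl-3-{[isopropoxy(dimethyl)silyl]methyl}cyclohex-1-en-1-yl trifluoromethanesulfonate | O=S(=O)(OC1=C[C@](C)(C[Si](C)(C)OC(C)C)CCC1)C(F)(F)F | intermediate
6 | (R)-[(1,3-dimethylcyclohex-2-en-1-yl)methyl](isopropoxy)dimethylsilane | CC1=C[C@](C)(C[Si](C)(C)OC(C)C)CCC1 | intermediate
7 | (R)-(1,3-dimethylcyclohex-2-en-1-yl)methanol | CC1=C[C@](C)(CO)CCC1 | intermediate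
8 | (R)-1-[(ethenyloxy)methyl]-1,3-dimethylcyclohex-2-ene | CC1=C[C@](C)(COC=C)CCC1 | intermediate
9 | hex-5-ynoic acid | C#CCCCC(=O)O | starting material
10 | hex-5-ynoyl chloride | C#CCCCC(=O)Cl | intermediate
11 | (but-3-yn-1-yl)ketene | C#CCCC=C=O | intermediate
12 | 2-(but-3-yn-1-yl)-3-{[(1R)-1,3-dimethylcyclohex-2-en-1-yl]methoxy}cyclobutan-1-one (stereoisomer mixture at C2/C3 of the cyclobutanone) | CC1=C[C@](C)(COC2CC(=O)C2CCC#C)CCC1 | intermediate
13 | ring-opened 1,4-zwitterion (C6 oxocarbenium ion, C8–C9 tin enolate; drawn metal-free) | CC1=C[C@](C)(C[O+]=CCC([O-])=CCCC#C)CCC1 | intermediate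
14 | C10 carbocation with closed tetrahydrofuran (C5–C6 bond formed; enolate drawn metal-free) | C#CCCC=C([O-])C[C@@H]1OC[C@]2(C)CCC[C+](C)[C@H]12 | intermediate
15 | tricyclic keto ether, 9-(but-3-yn-1-yl)-6α,18-epoxy-4β,10β-dimethyl-5βH-decalin-8-one (C9 epimers) | C#CCCC1C(=O)C[C@@H]2OC[C@]3(C)CCC[C@@]1(C)[C@H]23 | intermediate
16 | bis-silyl dienol ether (C5=C6 and C7=C8–OSiEt3; C18–OSiEt3; C9 epimers) | C#CCCC1C(O[Si](CC)(CC)CC)=CC=C2[C@]1(C)CCC[C@@]2(C)CO[Si](CC)(CC)CC | intermediate
17 | trans-fused enone (5αH, 9αH, 10β-Me, 4β-Me, 18-OSiEt3, C6=C7, C8=O, 9β-butynyl) | O=C1C=C[C@@H]2[C@](C)(CCC[C@@]2(C)CO[Si](CC)(CC)CC)[C@H]1CCC#C | intermediate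
18 | 6α,7α-epoxy-8-ketone | O=C1[C@@H]3O[C@@H]3[C@@H]2[C@](C)(CCC[C@@]2(C)CO[Si](CC)(CC)CC)[C@H]1CCC#C | intermediate
19 | 6α-hydroxy-8-ketone | O=C1C[C@H](O)[C@@H]2[C@](C)(CCC[C@@]2(C)CO[Si](CC)(CC)CC)[C@H]1CCC#C | intermediate
20 | 6α,18-bis(triethylsilyloxy)-8-ketone | O=C1C[C@H](O[Si](CC)(CC)CC)[C@@H]2[C@](C)(CCC[C@@]2(C)CO[Si](CC)(CC)CC)[C@H]1CCC#C | intermediate
21 | 8(17)-methylene compound with 9β-(but-3-yn-1-yl) chain | C=C1C[C@H](O[Si](CC)(CC)CC)[C@@H]2[C@](C)(CCC[C@@]2(C)CO[Si](CC)(CC)CC)[C@H]1CCC#C | intermediate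
22 | (E)-alkenyl(dimethyl)alane (Al on C14) | C=C1C[C@H](O[Si](CC)(CC)CC)[C@@H]2[C@](C)(CCC[C@@]2(C)CO[Si](CC)(CC)CC)[C@H]1CC/C(C)=C/[Al](C)C | intermediate
23 | (E)-allylic alcohol (C15–OH) | C=C1C[C@H](O[Si](CC)(CC)CC)[C@@H]2[C@](C)(CCC[C@@]2(C)CO[Si](CC)(CC)CC)[C@H]1CC/C(C)=C/CO | intermediate
24 | (E)-enal (C15 aldehyde) | C=C1C[C@H](O[Si](CC)(CC)CC)[C@@H]2[C@](C)(CCC[C@@]2(C)CO[Si](CC)(CC)CC)[C@H]1CC/C(C)=C/C=O | intermediate
25 | 4-methylfuran-2(5H)-one | CC1=CC(=O)OC1 | starting material
26 | 4-methyl-2-(trimethylsilyloxy)furan | Cc1coc(O[Si](C)(C)C)c1 | intermediate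
27 | (15S,16S)-15-hydroxy butenolide, 6α,18-bis(triethylsilyl) ether | C=C1C[C@H](O[Si](CC)(CC)CC)[C@@H]2[C@](C)(CCC[C@@]2(C)CO[Si](CC)(CC)CC)[C@H]1CC/C(C)=C/[C@H](O)[C@H]1OC(=O)C=C1C | intermediate
28 | 6α,15,18-tris(triethylsilyl) ether | C=C1C[C@H](O[Si](CC)(CC)CC)[C@@H]2[C@](C)(CCC[C@@]2(C)CO[Si](CC)(CC)CC)[C@H]1CC/C(C)=C/[C@H](O[Si](CC)(CC)CC)[C@H]1OC(=O)C=C1C | intermediate
29 | 18-aldehyde, 6α,15-bis(triethylsilyl) ether | C=C1C[C@H](O[Si](CC)(CC)CC)[C@@H]2[C@](C)(CCC[C@@]2(C)C=O)[C@H]1CC/C(C)=C/[C@H](O[Si](CC)(CC)CC)[C@H]1OC(=O)C=C1C | intermediate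
30 | CNP0113661.1 | C=C1C[C@H](O)[C@@H]2[C@](C)(CCC[C@@]2(C)C=O)[C@H]1CC/C(C)=C/[C@H](O)[C@H]1OC(=O)C=C1C | target

**Step count and risks**

Total step count: 18. Longest linear sequence: 17 steps (steps 1–13 and 15–18).

Steps most likely to fail:

Step 6 (Proposed new method). What may go wrong: zwitterion 13 may lose a proton to give the open β-alkoxy enone, cation 14 may lose a proton before the enolate closes ring B, or ring B may close on the β face of C10. The fallback uses known reactions, sets out from 8 (with acid chloride 10) and returns at 15. C-acylation of vinyl ether 8 with 10 (pyridine, CH2Cl2, then Et3N to eliminate HCl) gives the (E)-β-alkoxy enone F1. Kinetic enolisation (LDA, TMSCl, THF, −78 °C) gives the 1-alkoxy-3-silyloxy diene F2. A thermal intramolecular Diels–Alder reaction through the same C18–O tether (toluene, 170 °C, sealed tube) gives the tricyclic silyl enol ether F3, and mild hydrolysis (1 M HCl, THF) gives 15.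

Step 7. What may go wrong: the β-elimination may stall at the silyl enol ether, the enone may re-add the C18 oxygen before it is silylated, or the primary silyl ether may be lost during methanolysis. The fallback sets out from 15 and returns at 17. Acetolytic cleavage of the ether (Ac2O, BF3·OEt2, 0 °C) gives the cis-fused 18-acetoxy enone F4. Equilibration through the dienolate (DBU, toluene, 80 °C) gives the trans-fused 18-acetoxy enone F5; in this series the oxygen can no longer re-add. Methanolysis (K2CO3, MeOH) gives the trans-fused 18-hydroxy enone F6, and silylation (TESCl, imidazole) gives 17.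

Step 15. What may go wrong: facial or syn/anti control in the aldol with the β,β-disubstituted enal may be poor. The fallback sets out from 24 and returns at 28, replacing steps 15 and 16. An Evans syn-glycolate aldol of 24 with the boron enolate of (R)-4-benzyl-3-[(4-methoxybenzyloxy)acetyl]oxazolidin-2-one (Bu2BOTf, Et3N) gives the syn aldol adduct F7. Transamidation (MeNHOMe·HCl, AlMe3) gives the Weinreb amide F8, and silylation (TESOTf, 2,6-lutidine) gives the 15-silyl ether F9. MeMgBr gives the methyl ketone F10, and DDQ removes the PMB group to give the α-hydroxy ketone F11. (Triphenylphosphoranylidene)ketene (toluene, reflux; O-acylation then intramolecular Wittig reaction) closes the butenolide and gives 28.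

Further compounds
F1 | step 6 | (E)-1-{[(1R)-1,3-dimethylcyclohex-2-en-1-yl]methoxy}oct-1-en-7-yn-3-one | CC1=C[C@](C)(CO/C=C/C(=O)CCCC#C)CCC1
F2 | step 6 | 1-alkoxy-3-(trimethylsilyloxy)octa-1,3-dien-7-yne (alkoxy = ring-A methoxy unit) | CC1=C[C@](C)(CO/C=C/C(O[Si](C)(C)C)=CCCC#C)CCC1
F3 | step 6 | tricyclic silyl enol ether (C7=C8–OSiMe3) | C#CCCC1C(O[Si](C)(C)C)=C[C@@H]2OC[C@]3(C)CCC[C@@]1(C)[C@H]23
F4 | step 7 | cis-fused 18-acetoxy enone (5βH; C9 epimers) | O=C1C=C[C@H]2[C@](C)(CCC[C@@]2(C)COC(C)=O)C1CCC#C
F5 | step 7 | trans-fused 18-acetoxy enone (5αH, 9αH) | O=C1C=C[C@@H]2[C@](C)(CCC[C@@]2(C)COC(C)=O)[C@H]1CCC#C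
F6 | step 7 | trans-fused 18-hydroxy enone (5αH, 9αH) | O=C1C=C[C@@H]2[C@](C)(CCC[C@@]2(C)CO)[C@H]1CCC#C
F7 | step 15 | syn-glycolate aldol adduct (15-OH, 16-OPMB, N-acyl (R)-4-benzyloxazolidinone) | C=C1C[C@H](O[Si](CC)(CC)CC)[C@@H]2[C@](C)(CCC[C@@]2(C)CO[Si](CC)(CC)CC)[C@H]1CC/C(C)=C/[C@H](O)[C@@H](OCc3ccc(OC)cc3)C(=O)N3[C@H](Cc4ccccc4)COC3=O
F8 | step 15 | Weinreb amide (15-OH, 16-OPMB) | C=C1C[C@H](O[Si](CC)(CC)CC)[C@@H]2[C@](C)(CCC[C@@]2(C)CO[Si](CC)(CC)CC)[C@H]1CC/C(C)=C/[C@H](O)[C@@H](OCc3ccc(OC)cc3)C(=O)N(C)OC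
F9 | step 15 | Weinreb amide 15-triethylsilyl ether | C=C1C[C@H](O[Si](CC)(CC)CC)[C@@H]2[C@](C)(CCC[C@@]2(C)CO[Si](CC)(CC)CC)[C@H]1CC/C(C)=C/[C@H](O[Si](CC)(CC)CC)[C@@H](OCc3ccc(OC)cc3)C(=O)N(C)OC
F10 | step 15 | methyl ketone (16-OPMB, 15-OSiEt3) | C=C1C[C@H](O[Si](CC)(CC)CC)[C@@H]2[C@](C)(CCC[C@@]2(C)CO[Si](CC)(CC)CC)[C@H]1CC/C(C)=C/[C@H](O[Si](CC)(CC)CC)[C@@H](OCc3ccc(OC)cc3)C(C)=O
F11 | step 15 | α-hydroxy methyl ketone (16-OH, 15-OSiEt3) | C=C1C[C@H](O[Si](CC)(CC)CC)[C@@H]2[C@](C)(CCC[C@@]2(C)CO[Si](CC)(CC)CC)[C@H]1CC/C(C)=C/[C@H](O[Si](CC)(CC)CC)[C@@H](O)C(C)=O
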